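**Plan**
- Cuts: (i) the bond between the tetrasubstituted alkene carbon of the cycloheptene and the CH2CH2 bridge (alkyllithium 1,2-addition, then oxidative 1,3-transposition); (ii) the oxepane O–CMe2 bond (epoxide opening); (iii) in the cyclohexane, the bond between the quaternary C(CH3) and the bridge-bearing CH (1,2-shift).
- Enabling feature: in the cyclohexane of the benzoxepane half, the quaternary ring-fusion carbon (CH3, oxepane CH2) lies directly beside the O-bearing ring-fusion CH. That pair is a 2,2-disubstituted cyclohexanone retron, so the quaternary carbon can be an oxirane carbon on a cyclopentanol whose ring CH migrates onto it.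
- Forward, oxepane half: cyclopentenone → cyclopentanone (hydride-shift rearrangement) → cyclohexanone (ring expansion) → oxepane (7-endo epoxide opening). Hydroazulene half: cyclopentenone → seven-membered ring by ring-closing metathesis. The halves are joined last.
- Stereochemistry: a CBS reduction is relayed by directed epoxidation and two stereospecific 1,2-shifts (H, then C) to the three cyclohexane carbons; axial hydride sets the ring-fusion CH–O; Shi epoxidation sets the oxepane carbinol; asymmetric methyl addition plus OH-directed hydrogenation set the hydroazulene; a convex-face Luche reduction sets the allylic alcohol.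

Key step: step 8

Assumption: 2-allyl-3-methylcyclopent-2-en-1-one (1) and the Weinreb amide 22 are taken as purchasable, and each chiral reagent is used as the enantiomer that gives the configuration drawn.

**Step 1**
Reactants: 1 2-allyl-3-methylcyclopent-2-en-1-one
Product: 2 (R)-2-allyl-3-methylcyclopent-2-en-1-ol
Conditions: (S)-2-methyl-CBS-oxazaborolidine (20 mol %), catecholborane, toluene, −78 °C
Reagents that add atoms: none
Why: Corey–Bakshi–Shibata reduction: the oxazaborolidine binds the ketone anti to the substituted alkenyl arm and delivers hydride to one carbonyl face, which should give the R carbinol, while catecholborane leaves the terminal alkene untouched.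

**Step 2**
Reactants: 2 (R)-2-allyl-3-methylcyclopent-2-en-1-ol
Product: 3 (1R,2R,5S)-1-allyl-5-methyl-6-oxabicyclo[3.1.0]hexan-2-ol (oxirane oxygen cis to OH)
Conditions: VO(acac)2 (2 mol %), t-BuOOH, CH2Cl2, 0 °C
Reagents that add atoms: tert-butyl hydroperoxide CC(C)(C)OO
Why: Hydroxyl-directed vanadium-catalysed epoxidation of an allylic alcohol: the vanadate ester delivers oxygen to the tetrasubstituted ring alkene on the face of the hydroxyl group, and the homoallylic terminal alkene is too unreactive to compete.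

**Step 3**
Reactants: 3 epoxy alcohol
Product: 4 tert-butyldimethylsilyl ether of 3
Conditions: TBSCl, imidazole, DMF, 0 °C to rt
Reagents that add atoms: tert-butyldimethylsilyl chloride CC(C)(C)[Si](C)(C)Cl
Why: Standard silylation of the secondary alcohol, which turns the carbinol CH into the hydride donor for step 4.

**Step 4**
Reactants: 4 epoxy silyl ether
Product: 5 (2S,3S)-2-allyl-3-[(tert-butyldimethylsilyl)oxy]-3-methylcyclopentan-1-one (allyl cis to the silyloxy group)
Conditions: TBSOTf (0.3 equiv), i-Pr2NEt (0.4 equiv), 4 Å molecular sieves, CH2Cl2, −40 °C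
Reagents that add atoms: none
Why: Non-aldol aldol rearrangement (semipinacol rearrangement with 1,2-hydride shift): the silyl triflate silylates the oxirane oxygen, the tertiary C–O bond next to the CH–OSi carbon breaks as the antiperiplanar carbinol hydrogen shifts across with inversion, so allyl ends cis to the new tertiary silyloxy group, and the O-silyl oxocarbenium ion gives the silyl triflate back.

**Step 5**
Reactants: 6 6-methylhept-5-en-2-one; 7 2,4,6-triisopropylbenzenesulfonohydrazide
Product: 8 6-methylhept-5-en-2-one 2,4,6-triisopropylbenzenesulfonylhydrazone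
Conditions: MeOH, HCl (cat.), rt
Reagents that add atoms: none
Why: Acid-catalysed condensation of a methyl ketone with an arylsulfonyl hydrazide to the hydrazone needed for the Shapiro reaction.

**Step 6**
Reactants: 8 sulfonylhydrazone; 5 cyclopentanone
Product: 10 2-allyl-3-[(tert-butyldimethylsilyl)oxy]-3-methyl-1-(6-methylhepta-1,5-dien-2-yl)cyclopentan-1-ol (OH, allyl and silyloxy all cis), via 2-lithio-6-methylhepta-1,5-diene 9 (not isolated)
Conditions: n-BuLi (2.1 equiv), THF, −78 to 0 °C; CeCl3, −78 °C; then 5, −78 °C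
Reagents that add atoms: none
Why: Shapiro reaction (deprotonation at the methyl group gives the less substituted vinyllithium) followed by organocerium 1,2-addition, which should occur on the ketone face opposite to the allyl and silyloxy groups and should suppress enolisation.

**Step 7**
Reactants: 10 tertiary allylic alcohol
Product: 11 the corresponding 1-[(S)-2-(4-methylpent-3-en-1-yl)oxiran-2-yl]cyclopentan-1-ol
Conditions: VO(acac)2 (3 mol %), t-BuOOH, CH2Cl2, 0 °C
Reagents that add atoms: tert-butyl hydroperoxide CC(C)(C)OO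
Why: Hydroxyl-directed vanadium-catalysed epoxidation: in the vanadate transition state the alkene substituent avoids the bulky allyl-bearing ring CH (allylic 1,2-strain) and eclipses the ring CH2, so oxygen should reach one diastereotopic face (the erythro-type outcome known for 2-substituted allylic alcohols), and the remote alkenes are not directed.

**Step 8**
Reactants: 11 epoxy alcohol
Product: 12 3-allyl-4-[(tert-butyldimethylsilyl)oxy]-2-(hydroxymethyl)-4-methyl-2-(4-methylpent-3-en-1-yl)cyclohexan-1-one (CH2OH, allyl and silyloxy on one face)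
Conditions: BF3·OEt2 (1.1 equiv), CH2Cl2, −78 °C
Reagents that add atoms: none
Why: BF3 binds the oxirane oxygen, the tertiary C–O bond ionises and the allyl-bearing ring CH of the cyclopentanol shifts from the carbinol carbon to the oxirane carbon anti to the leaving oxygen while the carbinol becomes the ketone, which enlarges the five-membered carbocycle to the six-membered one. The closest known reaction type is the Lewis acid-promoted semipinacol rearrangement of tertiary 2,3-epoxy alcohols with ring expansion (1-oxiranylcycloalkanol to 2-hydroxymethyl-2-alkylcycloalkanone). No ring is closed by cyclisation: the ring grows by a suprafacial 1,2-alkyl shift that inverts the terminus and retains the migrating carbon. The new quaternary stereocentre is fixed by the oxirane configuration from step 7 through that inversion, so CH2OH ends cis and the chain trans to the allyl group, and the allyl-bearing stereocentre is carried over unchanged. The step needs migration of the substituted CH and not of the ring CH2, and no hydride shift to an aldehyde: the secondary carbon is the better migrating group, its reactive rotamer puts the chain beside the small ring CH2 whereas the rotamer for CH2 migration eclipses the oxirane with the bulky methine, and carbonyl formation at the carbinol should make the carbon shift faster than a Meinwald pathway.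

**Step 9**
Reactants: 12 β-hydroxy ketone
Product: 13 3-allyl-2-(bromomethyl)-4-[(tert-butyldimethylsilyl)oxy]-4-methyl-2-(4-methylpent-3-en-1-yl)cyclohexan-1-one
Conditions: CBr4, PPh3, 2,6-lutidine, CH2Cl2, 0 °C to rt
Reagents that add atoms: carbon tetrabromide BrC(Br)(Br)Br
Why: Appel reaction on the primary alcohol; the bromide masks the future angular methyl group so that this oxygen cannot open the epoxide made in step 11.

**Step 10**
Reactants: 13 bromo ketone
Product: 14 the corresponding cyclohexan-1-ol (OH cis to CH2Br)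
Conditions: NaBH4, MeOH, −20 °C
Reagents that add atoms: none
Why: Hydride reduction of a cyclohexanone by axial attack on the face away from the axial CH2Br group, which should give the equatorial alcohol cis to CH2Br.

**Step 11**
Reactants: 14 bromo alcohol
Product: 15 the (R)-3,3-dimethyloxiran-2-yl epoxide of 14
Conditions: Shi ketone (D-fructose-derived, 30 mol %), KHSO5 (as Oxone), K2CO3, Bu4NHSO4, MeCN/dimethoxymethane/aqueous borate buffer, 0 °C
Reagents that add atoms: potassium peroxymonosulfate [K+].[O-]S(=O)(=O)OO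
Why: Shi asymmetric epoxidation: the fructose-derived dioxirane epoxidises the trisubstituted alkene under reagent control, which should give the R-configured oxirane CH, and it does not touch the terminal alkene.

**Step 12**
Reactants: 15 epoxy alcohol
Product: 17 6-allyl-5a-(bromomethyl)-3,7-bis[(tert-butyldimethylsilyl)oxy]-2,2,7-trimethyldecahydro-1-benzoxepine (trans-fused), via oxepan-3-ol 16 (not isolated)
Conditions: camphorsulfonic acid (10 mol %), CH2Cl2, 0 °C; then 2,6-lutidine, TBSOTf, 0 °C
Reagents that add atoms: tert-butyldimethylsilyl triflate CC(C)(C)[Si](C)(C)OS(=O)(=O)C(F)(F)F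
Why: Acid-catalysed epoxide opening by the neighbouring equatorial hydroxyl in the 7-endo mode at the tertiary oxirane carbon (the carbon best able to carry positive charge), which keeps the CH–O configuration and gives the trans-fused oxepane, followed by silylation of the new secondary alcohol in the same flask.

**Step 13**
Reactants: 17 allyl compound
Product: 19 2-[5a-(bromomethyl)-3,7-bis(silyloxy)-2,2,7-trimethyldecahydro-1-benzoxepin-6-yl]ethan-1-ol, via aldehyde 18 (not isolated)
Conditions: O3, CH2Cl2/MeOH, −78 °C; then NaBH4, −78 °C to rt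
Reagents that add atoms: ozone [O-][O+]=O
Why: Ozonolysis of the only alkene left, with reductive work-up, cuts the allyl group down to the 2-hydroxyethyl arm.

**Step 14**
Reactants: 19 bromo alcohol
Product: 20 2-[(3R,5aR,6R,7S,9aR)-3,7-bis[(tert-butyldimethylsilyl)oxy]-2,2,5a,7-tetramethyldecahydro-1-benzoxepin-6-yl]ethan-1-ol
Conditions: Bu3SnH, AIBN, benzene, 80 °C
Reagents that add atoms: none
Why: Tin hydride radical dehalogenation turns CH2Br into the angular methyl group; it is placed after removal of both alkenes so that the neopentyl radical has no 5-exo cyclisation open to it.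

**Step 15**
Reactants: 20 primary alcohol
Product: 21 the corresponding 6-(2-iodoethyl) compound
Conditions: I2, PPh3, imidazole, CH2Cl2, 0 °C
Reagents that add atoms: iodine II
Why: Appel-type iodination of the primary alcohol.

**Step 16**
Reactants: 22 N-methoxy-N,2-dimethylpropanamide; 23 isopropenylmagnesium bromide
Product: 24 2,4-dimethylpent-1-en-3-one
Conditions: THF, 0 °C; aqueous NH4Cl
Reagents that add atoms: none
Why: Weinreb ketone synthesis: the chelated tetrahedral intermediate stops the Grignard addition at the ketone stage.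

**Step 17**
Reactants: 25 cyclopentane-1,3-dione; 26 allyl bromide
Product: 27 2-allylcyclopentane-1,3-dione
Conditions: KOH, H2O, rt
Reagents that add atoms: none
Why: C-alkylation of the enolate of a cyclic 1,3-diketone by an allylic halide in water.

**Step 18**
Reactants: 27 2-allylcyclopentane-1,3-dione
Product: 28 2-allyl-3-chlorocyclopent-2-en-1-one
Conditions: (COCl)2, DMF (cat.), CH2Cl2, 0 °C to rt
Reagents that add atoms: oxalyl chloride O=C(Cl)C(=O)Cl
Why: Conversion of the enolised 1,3-diketone to the vinylogous acid chloride by the Vilsmeier-type reagent.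

**Step 19**
Reactants: 24 2,4-dimethylpent-1-en-3-one; 28 β-chloro enone
Product: 30 2-allyl-3-(2,4-dimethyl-3-oxopent-4-en-2-yl)cyclopent-2-en-1-one, via lithium dienolate 29 (not isolated)
Conditions: lithium diisopropylamide, THF, −78 °C; then 28, −78 to 0 °C
Reagents that add atoms: none
Why: Addition–elimination on a β-chloro enone: the cross-conjugated lithium enolate (only the isopropyl α-hydrogen can be removed) adds through its tetrasubstituted carbon to the β-carbon and chloride leaves, forming the quaternary carbon.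

**Step 20**
Reactants: 30 trienedione
Product: 31 4,4,6-trimethyl-2,3,4,8-tetrahydroazulene-1,5-dione
Conditions: RuCl2(=CHPh)(PCy3)(H2IMes) (second-generation Grubbs catalyst, 5 mol %), toluene, 80 °C
Reagents that add atoms: none
Why: Ring-closing metathesis between the allyl group and the isopropenyl ketone closes the seven-membered ring as a trisubstituted enone with loss of ethylene.

**Step 21**
Reactants: 31 dienedione
Product: 32 (R)-1-hydroxy-1,4,4,6-tetramethyl-2,3,4,8-tetrahydroazulen-5(1H)-one
Conditions: Me2Zn, Ti(O-i-Pr)4, chiral trans-cyclohexane-1,2-diamine bis(camphorsulfonamide) diol ligand (10 mol %), toluene, rt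
Reagents that add atoms: dimethylzinc C[Zn]C
Why: Catalytic asymmetric 1,2-addition of dimethylzinc to a cyclic enone, which should attack only the unhindered cyclopentenone carbonyl and, with the proper ligand enantiomer, give the R tertiary allylic alcohol.

**Step 22**
Reactants: 32 tertiary allylic alcohol
Product: 33 (1R,3aR,8aR)-1-hydroxy-1,4,4,6-tetramethyl-2,3,3a,4,8,8a-hexahydroazulen-5(1H)-one (cis-fused, ring-fusion hydrogens cis to OH)
Conditions: [Ir(cod)(PCy3)(py)]PF6 (5 mol %), H2 (1 atm), CH2Cl2, 0 °C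
Reagents that add atoms: none
Why: Hydroxyl-directed hydrogenation: the cationic iridium catalyst bound to the tertiary alcohol delivers both hydrogens to the tetrasubstituted alkene from the face of OH, which sets the cis ring fusion, while the electron-poor, undirected enone alkene should survive.

**Step 23**
Reactants: 33 hydroxy enone
Product: 34 triethylsilyl ether of 33
Conditions: TESOTf, 2,6-lutidine, CH2Cl2, −78 °C
Reagents that add atoms: triethylsilyl triflate CC[Si](CC)(CC)OS(=O)(=O)C(F)(F)F
Why: Silylation of the tertiary alcohol so that it cannot quench the organometallic reagent of step 24.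

**Step 24**
Reactants: 21 iodide; 34 enone
Product: 36 tertiary allylic alcohol joining both halves (carbinol epimers), via alkyllithium 35 (not isolated)
Conditions: t-BuLi (2.1 equiv), Et2O, −78 °C; CeCl3, THF, −78 °C; then 34, −78 to −40 °C
Reagents that add atoms: none
Why: Iodine–lithium exchange followed by organocerium 1,2-addition to the hindered enone carbonyl (the same addition is well known for 2,6,6-trimethylcyclohex-2-enone); the configuration of the new carbinol is of no consequence.

**Step 25**
Reactants: 36 tertiary allylic alcohol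
Product: 37 transposed tetrasubstituted enone (fully silylated 10-ketone)
Conditions: pyridinium chlorochromate, NaOAc, 4 Å molecular sieves, CH2Cl2, rt
Reagents that add atoms: none
Why: Babler–Dauben oxidative transposition: the chromate ester of the tertiary allylic alcohol undergoes [3,3]-shift and oxidation to the transposed enone.

**Step 26**
Reactants: 37 enone
Product: 38 tris-silyl ether of the target (S allylic alcohol)
Conditions: NaBH4, CeCl3·7H2O, MeOH, −78 °C
Reagents that add atoms: none
Why: Luche reduction: 1,2-hydride attack from the convex face of the cis-fused hydroazulene (the face of the ring-fusion hydrogens) should give the S allylic alcohol.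

**Step 27**
Reactants: 38 tris-silyl ether
Product: 39 CNP0276044.1
Conditions: tetrabutylammonium fluoride (Bu4NF), THF, 50 °C
Reagents that add atoms: none
Why: Fluoride-induced cleavage of the three silyl ethers.

**Compound list**
1 | 2-allyl-3-methylcyclopent-2-en-1-one | C=CCC1=C(C)CCC1=O | starting material
2 | (R)-2-allyl-3-methylcyclopent-2-en-1-ol | C=CCC1=C(C)CC[C@H]1O | intermediate
3 | (1R,2R,5S)-1-allyl-5-methyl-6-oxabicyclo[3.1.0]hexan-2-ol | C=CC[C@]12O[C@@]1(C)CC[C@H]2O | intermediate
4 | tert-butyldimethylsilyl ether of 3 | C=CC[C@]12O[C@@]1(C)CC[C@H]2O[Si](C)(C)C(C)(C)C | intermediate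
5 | (2S,3S)-2-allyl-3-[(tert-butyldimethylsilyl)oxy]-3-methylcyclopentan-1-one | C=CC[C@@H]1C(=O)CC[C@]1(C)O[Si](C)(C)C(C)(C)C | intermediate
6 | 6-methylhept-5-en-2-one | CC(=O)CCC=C(C)C | starting material
7 | 2,4,6-triisopropylbenzenesulfonohydrazide | CC(C)c1cc(C(C)C)c(S(=O)(=O)NN)c(C(C)C)c1 | starting material
8 | 6-methylhept-5-en-2-one 2,4,6-triisopropylbenzenesulfonylhydrazone | CC(CCC=C(C)C)=NNS(=O)(=O)c1c(C(C)C)cc(C(C)C)cc1C(C)C | intermediate
9 | 2-lithio-6-methylhepta-1,5-diene | [Li]C(=C)CCC=C(C)C | intermediate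
10 | 2-allyl-3-(TBSO)-3-methyl-1-(6-methylhepta-1,5-dien-2-yl)cyclopentan-1-ol, OH/allyl/OTBS cis | C=CC[C@@H]1[C@@](O)(C(=C)CCC=C(C)C)CC[C@]1(C)O[Si](C)(C)C(C)(C)C | intermediate
11 | 2-allyl-3-(TBSO)-3-methyl-1-[(S)-2-(4-methylpent-3-en-1-yl)oxiran-2-yl]cyclopentan-1-ol | C=CC[C@@H]1[C@@](O)([C@@]2(CO2)CCC=C(C)C)CC[C@]1(C)O[Si](C)(C)C(C)(C)C | intermediate
12 | 3-allyl-4-(TBSO)-2-(hydroxymethyl)-4-methyl-2-(4-methylpent-3-en-1-yl)cyclohexan-1-one | C=CC[C@@H]1[C@@](CO)(CCC=C(C)C)C(=O)CC[C@]1(C)O[Si](C)(C)C(C)(C)C | intermediate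
13 | 3-allyl-2-(bromomethyl)-4-(TBSO)-4-methyl-2-(4-methylpent-3-en-1-yl)cyclohexan-1-one | C=CC[C@@H]1[C@@](CBr)(CCC=C(C)C)C(=O)CC[C@]1(C)O[Si](C)(C)C(C)(C)C | intermediate
14 | 3-allyl-2-(bromomethyl)-4-(TBSO)-4-methyl-2-(4-methylpent-3-en-1-yl)cyclohexan-1-ol, OH cis to CH2Br | C=CC[C@@H]1[C@@](CBr)(CCC=C(C)C)[C@H](O)CC[C@]1(C)O[Si](C)(C)C(C)(C)C | intermediate
15 | (R)-3,3-dimethyloxiran-2-yl epoxide of 14 | C=CC[C@@H]1[C@@](CBr)(CC[C@H]2OC2(C)C)[C@H](O)CC[C@]1(C)O[Si](C)(C)C(C)(C)C | intermediate
16 | 6-allyl-5a-(bromomethyl)-7-(TBSO)-2,2,7-trimethyldecahydro-1-benzoxepin-3-ol | C=CC[C@@H]1[C@@]2(CBr)CC[C@@H](O)C(C)(C)O[C@@H]2CC[C@]1(C)O[Si](C)(C)C(C)(C)C | intermediate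
17 | 6-allyl-5a-(bromomethyl)-3,7-bis(TBSO)-2,2,7-trimethyldecahydro-1-benzoxepine | C=CC[C@@H]1[C@@]2(CBr)CC[C@@H](O[Si](C)(C)C(C)(C)C)C(C)(C)O[C@@H]2CC[C@]1(C)O[Si](C)(C)C(C)(C)C | intermediate
18 | 2-[5a-(bromomethyl)-3,7-bis(TBSO)-2,2,7-trimethyldecahydro-1-benzoxepin-6-yl]acetaldehyde | O=CC[C@@H]1[C@@]2(CBr)CC[C@@H](O[Si](C)(C)C(C)(C)C)C(C)(C)O[C@@H]2CC[C@]1(C)O[Si](C)(C)C(C)(C)C | intermediate
19 | 2-[5a-(bromomethyl)-3,7-bis(TBSO)-2,2,7-trimethyldecahydro-1-benzoxepin-6-yl]ethan-1-ol | OCC[C@@H]1[C@@]2(CBr)CC[C@@H](O[Si](C)(C)C(C)(C)C)C(C)(C)O[C@@H]2CC[C@]1(C)O[Si](C)(C)C(C)(C)C | intermediate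
20 | 2-[(3R,5aR,6R,7S,9aR)-3,7-bis(TBSO)-2,2,5a,7-tetramethyldecahydro-1-benzoxepin-6-yl]ethan-1-ol | OCC[C@@H]1[C@@]2(C)CC[C@@H](O[Si](C)(C)C(C)(C)C)C(C)(C)O[C@@H]2CC[C@]1(C)O[Si](C)(C)C(C)(C)C | intermediate
21 | (3R,5aR,6R,7S,9aR)-3,7-bis(TBSO)-6-(2-iodoethyl)-2,2,5a,7-tetramethyldecahydro-1-benzoxepine | ICC[C@@H]1[C@@]2(C)CC[C@@H](O[Si](C)(C)C(C)(C)C)C(C)(C)O[C@@H]2CC[C@]1(C)O[Si](C)(C)C(C)(C)C | intermediate
22 | N-methoxy-N,2-dimethylpropanamide | CC(C)C(=O)N(C)OC | starting material
23 | isopropenylmagnesium bromide | C=C(C)[Mg]Br | starting material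
24 | 2,4-dimethylpent-1-en-3-one | CC(C)C(=O)C(C)=C | intermediate
25 | cyclopentane-1,3-dione | O=C1CCC(=O)C1 | starting material
26 | allyl bromide | C=CCBr | starting material
27 | 2-allylcyclopentane-1,3-dione | C=CCC1C(=O)CCC1=O | intermediate
28 | 2-allyl-3-chlorocyclopent-2-en-1-one | C=CCC1=C(Cl)CCC1=O | intermediate
29 | lithium 2,4-dimethylpenta-1,3-dien-3-olate | [Li]OC(=C(C)C)C(C)=C | intermediate
30 | 2-allyl-3-(2,4-dimethyl-3-oxopent-4-en-2-yl)cyclopent-2-en-1-one | C=CCC1=C(C(C)(C)C(=O)C(C)=C)CCC1=O | intermediate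
31 | 4,4,6-trimethyl-2,3,4,8-tetrahydroazulene-1,5-dione | CC1=CCC2=C(CCC2=O)C(C)(C)C1=O | intermediate
32 | (R)-1-hydroxy-1,4,4,6-tetramethyl-2,3,4,8-tetrahydroazulen-5(1H)-one | CC1=CCC2=C(CC[C@@]2(C)O)C(C)(C)C1=O | intermediate
33 | (1R,3aR,8aR)-1-hydroxy-1,4,4,6-tetramethyl-2,3,3a,4,8,8a-hexahydroazulen-5(1H)-one | CC1=CC[C@@H]2[C@@H](CC[C@@]2(C)O)C(C)(C)C1=O | intermediate
34 | triethylsilyl ether of 33 | CC1=CC[C@@H]2[C@@H](CC[C@@]2(C)O[Si](CC)(CC)CC)C(C)(C)C1=O | intermediate
35 | 2-[(3R,5aR,6R,7S,9aR)-3,7-bis(TBSO)-2,2,5a,7-tetramethyldecahydro-1-benzoxepin-6-yl]ethyllithium | [Li]CC[C@@H]1[C@@]2(C)CC[C@@H](O[Si](C)(C)C(C)(C)C)C(C)(C)O[C@@H]2CC[C@]1(C)O[Si](C)(C)C(C)(C)C | intermediate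
36 | coupled tertiary allylic alcohol (5-hydroxy-5-[2-(benzoxepinyl)ethyl]hexahydroazulene, carbinol epimers) | CC1=CC[C@@H]2[C@@H](CC[C@@]2(C)O[Si](CC)(CC)CC)C(C)(C)C1(O)CC[C@@H]3[C@@]4(C)CC[C@@H](O[Si](C)(C)C(C)(C)C)C(C)(C)O[C@@H]4CC[C@]3(C)O[Si](C)(C)C(C)(C)C | intermediate
37 | transposed enone (tris-silyl ether, ketone in place of the allylic alcohol of the target) | CC1=C(CC[C@@H]2[C@@]3(C)CC[C@@H](O[Si](C)(C)C(C)(C)C)C(C)(C)O[C@@H]3CC[C@]2(C)O[Si](C)(C)C(C)(C)C)C(C)(C)[C@@H]2CC[C@@](C)(O[Si](CC)(CC)CC)[C@@H]2CC1=O | intermediate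
38 | tris-silyl ether of the target | CC1=C(CC[C@@H]2[C@@]3(C)CC[C@@H](O[Si](C)(C)C(C)(C)C)C(C)(C)O[C@@H]3CC[C@]2(C)O[Si](C)(C)C(C)(C)C)C(C)(C)[C@@H]2CC[C@@](C)(O[Si](CC)(CC)CC)[C@@H]2C[C@@H]1O | intermediate
39 | CNP0276044.1 | CC1=C(CC[C@@H]2[C@@]3(C)CC[C@@H](O)C(C)(C)O[C@@H]3CC[C@]2(C)O)C(C)(C)[C@@H]2CC[C@@](C)(O)[C@@H]2C[C@@H]1O | target

**Totals**
Total step count: 27. Longest linear sequence: 18 steps (steps 1–4, 6–15, 24–27).

**Steps most likely to fail**

1. Step 8. The unsubstituted ring CH2 may migrate in place of the allyl-bearing CH, or the oxirane may ionise without a carbon shift (elimination or aldehyde formation). Fallback, a β-hydroxy selenide ring expansion that sets out from 5 and 6 and comes back at 20: ketone 6 is turned with MeSeH and ZnCl2 into the selenoketal 6-methyl-2,2-bis(methylselanyl)hept-5-ene F1. Selenium–lithium exchange with n-BuLi gives the α-selanyl alkyllithium F2 (not isolated), which adds to 5 to give the β-hydroxy selenide F3. AgBF4 on alumina removes the selenium from the tertiary carbon and the more substituted ring carbon shifts, giving the 2-methyl-2-(4-methylpent-3-en-1-yl)cyclohexanone F4; here the quaternary configuration rests on the addition step and the epimers would have to be separated. NaBH4 gives the alcohol F5, Shi epoxidation the epoxide F6, acid the oxepanol F7 and TBSOTf the bis-silyl ether F8. Ozonolysis gives the aldehyde F9 (not isolated), which NaBH4 reduces to 20, so steps 9 and 14 fall away.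

2. Step 12. The hydroxyl may attack the secondary oxirane carbon (6-exo, tetrahydropyran) or the epoxide may rearrange before it is trapped. Fallback, sets out from 14 and comes back at 16: alkoxymercuration of the trisubstituted alkene with Hg(O2CCF3)2 closes the oxepane at the tertiary carbon and gives the organomercurial F10. NaBH4 under O2 replaces mercury by hydroxyl to give the oxepan-3-ol as a mixture of carbinol epimers F11. Dess–Martin periodinane gives the oxepan-3-one F12, and a CBS reduction with the proper catalyst enantiomer should give 16, which is silylated to 17 as before.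

3. Step 19. The hindered enolate may attack through oxygen, or proton transfer from the chloro enone may quench it before the quaternary carbon forms. Fallback, sets out from 27 and 24 and comes back at 30: 27 is converted with Tf2O and Et3N into 2-allyl-3-oxocyclopent-1-en-1-yl trifluoromethanesulfonate F13, and a palladium-catalysed α-alkenylation of ketone 24 (Pd2(dba)3, P(t-Bu)3, LiN(SiMe3)2, toluene) joins the two to give 30.

**Further compounds**
F1 | step 8 | 6-methyl-2,2-bis(methylselanyl)hept-5-ene | CC(C)=CCCC(C)([Se]C)[Se]C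
F2 | step 8 | 6-methyl-2-(methylselanyl)hept-5-en-2-yllithium | [Li]C(C)([Se]C)CCC=C(C)C
F3 | step 8 | 2-allyl-3-(TBSO)-3-methyl-1-[6-methyl-2-(methylselanyl)hept-5-en-2-yl]cyclopentan-1-ol | C=CC[C@@H]1[C@@](O)(C(C)([Se]C)CCC=C(C)C)CC[C@]1(C)O[Si](C)(C)C(C)(C)C
F4 | step 8 | 3-allyl-4-(TBSO)-2,4-dimethyl-2-(4-methylpent-3-en-1-yl)cyclohexan-1-one | C=CC[C@@H]1[C@@](C)(CCC=C(C)C)C(=O)CC[C@]1(C)O[Si](C)(C)C(C)(C)C
F5 | step 8 | 3-allyl-4-(TBSO)-2,4-dimethyl-2-(4-methylpent-3-en-1-yl)cyclohexan-1-ol | C=CC[C@@H]1[C@@](C)(CCC=C(C)C)[C@H](O)CC[C@]1(C)O[Si](C)(C)C(C)(C)C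
F6 | step 8 | (R)-3,3-dimethyloxiran-2-yl epoxide of F5 | C=CC[C@@H]1[C@@](C)(CC[C@H]2OC2(C)C)[C@H](O)CC[C@]1(C)O[Si](C)(C)C(C)(C)C
F7 | step 8 | 6-allyl-7-(TBSO)-2,2,5a,7-tetramethyldecahydro-1-benzoxepin-3-ol | C=CC[C@@H]1[C@@]2(C)CC[C@@H](O)C(C)(C)O[C@@H]2CC[C@]1(C)O[Si](C)(C)C(C)(C)C
F8 | step 8 | 6-allyl-3,7-bis(TBSO)-2,2,5a,7-tetramethyldecahydro-1-benzoxepine | C=CC[C@@H]1[C@@]2(C)CC[C@@H](O[Si](C)(C)C(C)(C)C)C(C)(C)O[C@@H]2CC[C@]1(C)O[Si](C)(C)C(C)(C)C
F9 | step 8 | 2-[3,7-bis(TBSO)-2,2,5a,7-tetramethyldecahydro-1-benzoxepin-6-yl]acetaldehyde | O=CC[C@@H]1[C@@]2(C)CC[C@@H](O[Si](C)(C)C(C)(C)C)C(C)(C)O[C@@H]2CC[C@]1(C)O[Si](C)(C)C(C)(C)C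
F10 | step 12 | [6-allyl-5a-(bromomethyl)-7-(TBSO)-2,2,7-trimethyldecahydro-1-benzoxepin-3-yl]mercury trifluoroacetate | C=CC[C@@H]1[C@@]2(CBr)CCC([Hg]OC(=O)C(F)(F)F)C(C)(C)O[C@@H]2CC[C@]1(C)O[Si](C)(C)C(C)(C)C
F11 | step 12 | 6-allyl-5a-(bromomethyl)-7-(TBSO)-2,2,7-trimethyldecahydro-1-benzoxepin-3-ol, carbinol epimers | C=CC[C@@H]1[C@@]2(CBr)CCC(O)C(C)(C)O[C@@H]2CC[C@]1(C)O[Si](C)(C)C(C)(C)C
F12 | step 12 | 6-allyl-5a-(bromomethyl)-7-(TBSO)-2,2,7-trimethyloctahydro-1-benzoxepin-3(2H)-one | C=CC[C@@H]1[C@@]2(CBr)CCC(=O)C(C)(C)O[C@@H]2CC[C@]1(C)O[Si](C)(C)C(C)(C)C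
F13 | step 19 | 2-allyl-3-oxocyclopent-1-en-1-yl trifluoromethanesulfonate | C=CCC1=C(OS(=O)(=O)C(F)(F)F)CCC1=O
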